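The plan rests on cutting the C2–C3 bond of the dihydrofuran ring. C2 is a benzylic ether carbon, bound to O1 and to the 3,4-dimethoxyphenyl ring, and C3 carries a CH2OH group which, raised to an ester, allows C3 to be generated as an aryl/ester-substituted rhodium carbene. A chiral dirhodium carboxylate then performs a 1,5 C–H insertion that forges C2–C3, closes the five-membered oxygen ring and fixes C2, and methoxide in the same flask relays this to the trans C3 centre. The substrate is an aryldiazoacetate carrying an ortho 3,4-dimethoxybenzyl ether, a methoxy group and an acetal-masked aldehyde, assembled in four steps from 5-bromovanillin.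

Key step: step 5

Assumption: the sense of induction (S-configured phthalimido-tert-leucinate catalyst giving 2R) is taken over from simpler 2-benzyloxyphenyl diazoacetates; should this substrate fall in the 2S series, the mirror-image catalyst Rh2(R-PTTL)4 is used with no other change.

Step 1
Reactants: 1 5-bromovanillin; 2 3,4-dimethoxybenzyl chloride
Product: 3 3-bromo-4-[(3,4-dimethoxyphenyl)methoxy]-5-methoxybenzaldehyde
Conditions: K2CO3, KI (cat.), DMF, 60 °C
Reagents that add atoms: none
Why: Williamson ether synthesis, in which the acidic para-formyl phenoxide of 1 displaces chloride from the activated benzylic chloride 2 (SN2, iodide catalysis) while aldehyde and aryl bromide are inert to K2CO3.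

Step 2
Reactants: 3 3-bromo-4-[(3,4-dimethoxyphenyl)methoxy]-5-methoxybenzaldehyde
Product: 4 1-bromo-2-[(3,4-dimethoxyphenyl)methoxy]-5-(dimethoxymethyl)-3-methoxybenzene
Conditions: HC(OMe)3, MeOH, PPTS (cat.), 50 °C; Et3N quench
Reagents that add atoms: trimethyl orthoformate, COC(OC)OC; methanol, CO
Why: Acid-catalysed acetalisation driven by the orthoformate as water scavenger masks the aldehyde against the zinc enolate, the diazo-transfer base and the hydride of later steps, the weak acid PPTS sparing the acid-sensitive dimethoxybenzyl aryl ether; the dimethyl acetal is chosen because it later cleaves in acid too mild to ionise the C2–O bond.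

Step 3
Reactants: 4 1-bromo-2-[(3,4-dimethoxyphenyl)methoxy]-5-(dimethoxymethyl)-3-methoxybenzene; 5 methyl bromoacetate
Product: 7 methyl 2-{2-[(3,4-dimethoxyphenyl)methoxy]-5-(dimethoxymethyl)-3-methoxyphenyl}acetate, via Reformatsky reagent 6 (not isolated)
Conditions: 5, Zn dust, TMSCl (cat.), THF, 40 °C; then 4, Pd(dba)2 (2 mol%), XPhos (4 mol%), THF, 60 °C; aq. NaHCO3 work-up, Et3N-washed silica
Reagents that add atoms: none
Why: Negishi-type palladium-catalysed α-arylation of an ester with a Reformatsky reagent, in which zerovalent palladium inserts into the C–Br bond, the zinc enolate 6 transmetalates and reductive elimination gives the arylacetate, the mild zinc enolate tolerating acetal and ethers and stopping at mono-arylation.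

Step 4
Reactants: 7 methyl 2-{2-[(3,4-dimethoxyphenyl)methoxy]-5-(dimethoxymethyl)-3-methoxyphenyl}acetate
Product: 8 methyl 2-diazo-2-{2-[(3,4-dimethoxyphenyl)methoxy]-5-(dimethoxymethyl)-3-methoxyphenyl}acetate
Conditions: p-ABSA, DBU, MeCN, 0 °C to rt; Et3N-washed silica
Reagents that add atoms: 4-acetamidobenzenesulfonyl azide (p-ABSA), CC(=O)Nc1ccc(cc1)S(=O)(=O)N=[N+]=[N-]
Why: Regitz diazo transfer, in which DBU deprotonates the benzylic ester-activated CH2, the enolate attacks the terminal azide nitrogen and the triazene collapses to the aryldiazoacetate and the sulfonamide, all under non-acidic conditions that keep the acetal.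

Step 5
Reactants: 8 methyl 2-diazo-2-{2-[(3,4-dimethoxyphenyl)methoxy]-5-(dimethoxymethyl)-3-methoxyphenyl}acetate
Product: 10 methyl (2R,3R)-2-(3,4-dimethoxyphenyl)-5-(dimethoxymethyl)-7-methoxy-2,3-dihydro-1-benzofuran-3-carboxylate (trans), via cis ester 9 (not isolated)
Conditions: Rh2(S-PTTL)4 (dirhodium tetrakis[N-phthaloyl-(S)-tert-leucinate], 1 mol%), toluene, −78 °C, slow addition of 8; then NaOMe (0.3 equiv), MeOH, 0 °C to rt
Reagents that add atoms: none
Why: The dirhodium tetracarboxylate expels N2 from 8 to give an electrophilic aryl/ester (donor/acceptor) rhodium carbene, which takes the neighbouring O–CH2–aryl C–H bond through a concerted, asynchronous, hydride-transfer-like three-centre transition state and so forms C2–C3 with retention at the reacting carbon. The closest known reaction type is the dirhodium carboxylate-catalysed enantioselective intramolecular C–H insertion of 2-benzyloxyphenyl diazoacetates to cis-2-aryl-2,3-dihydrobenzofuran-3-carboxylates, followed by base epimerisation to the trans esters. The dihydrofuran ring closes as a five-membered 1,5-insertion, the carbene carbon bonding to the fifth atom of the chain carbene C–aryl C–aryl C–O–CH2. C2 is set by the catalyst, whose chiral phthalimido-tert-leucinate ligands allow only one of the two enantiotopic benzylic hydrogens to reach the carbene (R expected with the S ligand); C3 is formed cis under kinetic control in 9 and is then set by thermodynamic control, as methoxide reversibly enolises the ester and reprotonation places CO2Me anti to the aryl group without breaking any bond at C2. The step needs site- and chemoselectivity over aromatic cycloaddition, ylide formation and carbene dimerisation, which is secured because this C–H bond is the only one held 1,5 to the carbene and is activated by both the oxygen lone pair and the electron-rich dimethoxyphenyl ring, and by slow addition at low temperature. The methyl ester and dimethyl acetal make every methoxide exchange degenerate, so the base step cannot scramble either group.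

Step 6
Reactants: 10 methyl (2R,3R)-2-(3,4-dimethoxyphenyl)-5-(dimethoxymethyl)-7-methoxy-2,3-dihydro-1-benzofuran-3-carboxylate
Product: 12 (2R,3S)-2-(3,4-dimethoxyphenyl)-3-(hydroxymethyl)-7-methoxy-2,3-dihydro-1-benzofuran-5-carbaldehyde, via acetal alcohol 11 (not isolated)
Conditions: LiAlH4, THF, 0 °C; then 1 M aq. HCl, THF, 0 °C to rt (short contact), NaHCO3 neutralisation
Reagents that add atoms: water, O
Why: Hydride reduction of the only reducible group (the ester) by LiAlH4, followed by specific-acid-catalysed acetal hydrolysis in the work-up, where the para-alkoxy-stabilised oxocarbenium ion lets the dimethyl acetal cleave in cold dilute acid that should not ionise the benzylic C2–O bond; both stereocentres are untouched and only the C3 descriptor changes with the substituent priorities.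

Step 7
Reactants: 12 (2R,3S)-2-(3,4-dimethoxyphenyl)-3-(hydroxymethyl)-7-methoxy-2,3-dihydro-1-benzofuran-5-carbaldehyde; 13 (formylmethylene)triphenylphosphorane
Product: 14 4-O-methylbalanophonin, (E)-3-[(2R,3S)-2-(3,4-dimethoxyphenyl)-3-(hydroxymethyl)-7-methoxy-2,3-dihydro-1-benzofuran-5-yl]prop-2-enal
Conditions: 13 (1.3 equiv), toluene, 80 °C
Reagents that add atoms: none
Why: Wittig olefination with a formyl-stabilised ylide, whose reversible addition under thermodynamic control should deliver the (E)-enal, the weakly basic ylide leaving the free alcohol and both stereocentres alone and its small excess limiting a second homologation.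

Compound list
1 | 5-bromovanillin (3-bromo-4-hydroxy-5-methoxybenzaldehyde) | COc1cc(C=O)cc(Br)c1O | starting material
2 | 3,4-dimethoxybenzyl chloride | COc1ccc(CCl)cc1OC | starting material
3 | 3-bromo-4-[(3,4-dimethoxyphenyl)methoxy]-5-methoxybenzaldehyde | COc1ccc(COc2c(Br)cc(C=O)cc2OC)cc1OC | intermediate
4 | 1-bromo-2-[(3,4-dimethoxyphenyl)methoxy]-5-(dimethoxymethyl)-3-methoxybenzene | COc1ccc(COc2c(Br)cc(C(OC)OC)cc2OC)cc1OC | intermediate
5 | methyl bromoacetate | COC(=O)CBr | starting material
6 | (2-methoxy-2-oxoethyl)zinc bromide, Reformatsky reagent (not isolated) | COC(=O)C[Zn]Br | intermediate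
7 | methyl 2-{2-[(3,4-dimethoxyphenyl)methoxy]-5-(dimethoxymethyl)-3-methoxyphenyl}acetate | COC(=O)Cc1cc(C(OC)OC)cc(OC)c1OCc1ccc(OC)c(OC)c1 | intermediate
8 | methyl 2-diazo-2-{2-[(3,4-dimethoxyphenyl)methoxy]-5-(dimethoxymethyl)-3-methoxyphenyl}acetate | COC(=O)C(=[N+]=[N-])c1cc(C(OC)OC)cc(OC)c1OCc1ccc(OC)c(OC)c1 | intermediate
9 | methyl (2R,3S)-2-(3,4-dimethoxyphenyl)-5-(dimethoxymethyl)-7-methoxy-2,3-dihydro-1-benzofuran-3-carboxylate, cis (not isolated) | COc1ccc([C@@H]2Oc3c(OC)cc(C(OC)OC)cc3[C@@H]2C(=O)OC)cc1OC | intermediate
10 | methyl (2R,3R)-2-(3,4-dimethoxyphenyl)-5-(dimethoxymethyl)-7-methoxy-2,3-dihydro-1-benzofuran-3-carboxylate, trans | COc1ccc([C@@H]2Oc3c(OC)cc(C(OC)OC)cc3[C@H]2C(=O)OC)cc1OC | intermediate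
11 | [(2R,3S)-2-(3,4-dimethoxyphenyl)-5-(dimethoxymethyl)-7-methoxy-2,3-dihydro-1-benzofuran-3-yl]methanol (not isolated) | COc1ccc([C@@H]2Oc3c(OC)cc(C(OC)OC)cc3[C@H]2CO)cc1OC | intermediate
12 | (2R,3S)-2-(3,4-dimethoxyphenyl)-3-(hydroxymethyl)-7-methoxy-2,3-dihydro-1-benzofuran-5-carbaldehyde | COc1ccc([C@@H]2Oc3c(OC)cc(C=O)cc3[C@H]2CO)cc1OC | intermediate
13 | (formylmethylene)triphenylphosphorane | O=CC=P(c1ccccc1)(c1ccccc1)c1ccccc1 | starting material
14 | 4-O-methylbalanophonin, (E)-3-[(2R,3S)-2-(3,4-dimethoxyphenyl)-3-(hydroxymethyl)-7-methoxy-2,3-dihydro-1-benzofuran-5-yl]prop-2-enal | COc1ccc([C@@H]2Oc3c(OC)cc(/C=C/C=O)cc3[C@H]2CO)cc1OC | target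

Total step count: 7. Longest linear sequence: 7 steps (1 to 14).

Steps most likely to fail

Step 5. The catalyst may discriminate the two enantiotopic benzylic hydrogens poorly on this 1,2,3-trisubstituted arene, where the flanking methoxy group twists the benzyloxy group out of plane. Carbene dimerisation may compete, and the methoxide stage may open the ring by β-elimination of the phenoxide and so erode C2. The fallback replaces catalyst control by auxiliary control and avoids the base stage. It sets out from 7, whose methyl ester is cleaved with KOSiMe3 in THF to potassium 2-{2-[(3,4-dimethoxyphenyl)methoxy]-5-(dimethoxymethyl)-3-methoxyphenyl}acetate F1. This salt is esterified (EDC·HCl, DMAP, CH2Cl2) with (2R)-2-hydroxy-1-(pyrrolidin-1-yl)propan-1-one to the lactamide arylacetate F2, and Regitz diazo transfer (p-ABSA, DBU, MeCN) gives the lactamide aryldiazoacetate F3. Rh2(DOSP)4 (dirhodium tetrakis[N-(4-dodecylbenzenesulfonyl)prolinate]) of the matching handedness in CH2Cl2 should then effect the same 1,5 C–H insertion under matched auxiliary and catalyst control, giving the trans-dihydrobenzofuran lactamide ester F4, which is purified as a single diastereomer. LiBH4 in THF reduces the activated ester of F4 and releases the auxiliary alcohol, and the route is rejoined at 11, which is hydrolysed to 12 as in the acid stage of step 6. The auxiliary is written as the R enantiomer expected to lead to 2R; its mirror image is taken if the sense proves opposite.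

Step 3. Oxidative addition or transmetalation may stall at the electron-rich ortho-alkoxy aryl bromide, the methyl ester zinc enolate may self-condense, or the zinc halide and the work-up may strip the acetal. The fallback uses carbonyl addition in place of cross-coupling and hydrazone cleavage in place of diazo transfer. It sets out from 4: bromine–lithium exchange (n-BuLi, THF, −78 °C) and inverse addition to excess dimethyl oxalate should give methyl 2-{2-[(3,4-dimethoxyphenyl)methoxy]-5-(dimethoxymethyl)-3-methoxyphenyl}-2-oxoacetate F5. Condensation with TsNHNH2 in MeOH gives the tosylhydrazone F6, and DBU in CH2Cl2 expels sulfinate (Bamford–Stevens-type diazo formation) to rejoin the route at 8, bypassing 7.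

Step 7. The product enal may compete with the aldehyde for the ylide, leading to over-homologation to the dienal or to incomplete conversion when the ylide is rationed. The fallback homologates at the ester level and adjusts the oxidation state afterwards. It sets out from 12: Horner–Wadsworth–Emmons reaction with triethyl phosphonoacetate (LiCl, DBU, MeCN) gives ethyl (E)-3-[(2R,3S)-2-(3,4-dimethoxyphenyl)-3-(hydroxymethyl)-7-methoxy-2,3-dihydro-1-benzofuran-5-yl]prop-2-enoate F7. i-Bu2AlH (CH2Cl2, −78 °C) reduces it to (E)-3-[(2R,3S)-2-(3,4-dimethoxyphenyl)-3-(hydroxymethyl)-7-methoxy-2,3-dihydro-1-benzofuran-5-yl]prop-2-en-1-ol F8. MnO2 in CH2Cl2 then oxidises only the allylic alcohol, leaving the saturated primary alcohol, and the route is rejoined at 14.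

Further compounds
F1 | step 5 | potassium 2-{2-[(3,4-dimethoxyphenyl)methoxy]-5-(dimethoxymethyl)-3-methoxyphenyl}acetate | [K+].[O-]C(=O)Cc1cc(C(OC)OC)cc(OC)c1OCc1ccc(OC)c(OC)c1
F2 | step 5 | (2R)-1-oxo-1-(pyrrolidin-1-yl)propan-2-yl 2-{2-[(3,4-dimethoxyphenyl)methoxy]-5-(dimethoxymethyl)-3-methoxyphenyl}acetate | C[C@@H](OC(=O)Cc1cc(C(OC)OC)cc(OC)c1OCc1ccc(OC)c(OC)c1)C(=O)N1CCCC1
F3 | step 5 | (2R)-1-oxo-1-(pyrrolidin-1-yl)propan-2-yl 2-diazo-2-{2-[(3,4-dimethoxyphenyl)methoxy]-5-(dimethoxymethyl)-3-methoxyphenyl}acetate | C[C@@H](OC(=O)C(=[N+]=[N-])c1cc(C(OC)OC)cc(OC)c1OCc1ccc(OC)c(OC)c1)C(=O)N1CCCC1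
F4 | step 5 | (2R)-1-oxo-1-(pyrrolidin-1-yl)propan-2-yl (2R,3R)-2-(3,4-dimethoxyphenyl)-5-(dimethoxymethyl)-7-methoxy-2,3-dihydro-1-benzofuran-3-carboxylate | COc1ccc([C@@H]2Oc3c(OC)cc(C(OC)OC)cc3[C@H]2C(=O)O[C@H](C)C(=O)N4CCCC4)cc1OC
F5 | step 3 | methyl 2-{2-[(3,4-dimethoxyphenyl)methoxy]-5-(dimethoxymethyl)-3-methoxyphenyl}-2-oxoacetate | COC(=O)C(=O)c1cc(C(OC)OC)cc(OC)c1OCc1ccc(OC)c(OC)c1
F6 | step 3 | methyl 2-{2-[(3,4-dimethoxyphenyl)methoxy]-5-(dimethoxymethyl)-3-methoxyphenyl}-2-[2-(4-methylbenzenesulfonyl)hydrazinylidene]acetate | COC(=O)C(=NNS(=O)(=O)c1ccc(C)cc1)c1cc(C(OC)OC)cc(OC)c1OCc1ccc(OC)c(OC)c1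
F7 | step 7 | ethyl (E)-3-[(2R,3S)-2-(3,4-dimethoxyphenyl)-3-(hydroxymethyl)-7-methoxy-2,3-dihydro-1-benzofuran-5-yl]prop-2-enoate | COc1ccc([C@@H]2Oc3c(OC)cc(/C=C/C(=O)OCC)cc3[C@H]2CO)cc1OC
F8 | step 7 | (E)-3-[(2R,3S)-2-(3,4-dimethoxyphenyl)-3-(hydroxymethyl)-7-methoxy-2,3-dihydro-1-benzofuran-5-yl]prop-2-en-1-ol | COc1ccc([C@@H]2Oc3c(OC)cc(/C=C/CO)cc3[C@H]2CO)cc1OC
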